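Ring numbering: C1 (exocyclic methylene), C2=C3, C4 (CMe2), C5 (CH–O), C6, C7, C8(Me)=C9, C10, C11. The plan cuts C6–C7 of this 11-membered carbocycle. Once C5 is a ketone, its only enolisable neighbour is C6, because C4 is quaternary, and C7 is the unsubstituted allylic terminus of the C8=C9 alkene. With a removable ester on C6, one palladium-catalysed allylic alkylation forms C6–C7 and closes the ring in one operation. Its substrate is an open-chain β-keto ester that already holds the E-diene and the E-trisubstituted alkene and ends in a C7 allylic methyl carbonate. C5, the only stereocentre, is set afterwards by CBS reduction.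

Key step: step 9

Remark on the chemistry: the eleven-membered intermediates are assumed to flip quickly between their mirror-image ring conformers, so C5 (and, for a time, C6) is the only stereo-element that needs control.

Step 1
Reactants: 1 6-methylhept-5-en-2-one (sulcatone)
Product: 2 (5E)-7-hydroxy-6-methylhept-5-en-2-one
Conditions: SeO2 (cat.), t-BuOOH, salicylic acid (cat.), CH2Cl2, 0 °C to rt
Reagents that add atoms: tert-butyl hydroperoxide, CC(C)(C)OO (terminal source of the new oxygen, handed on through selenium dioxide, O=[Se]=O)
Why: Riley-type allylic oxidation (ene reaction of SeO2, then a [2,3]-sigmatropic shift) hydroxylates the methyl group trans to the chain of a trisubstituted alkene, which fixes the E geometry of C8=C9, and the methyl ketone is left alone at this temperature.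

Step 2
Reactants: 2 (5E)-7-hydroxy-6-methylhept-5-en-2-one
Product: 3 (5E)-7-[(tert-butyldimethylsilyl)oxy]-6-methylhept-5-en-2-one
Conditions: TBSCl, imidazole, CH2Cl2, 0 °C to rt
Reagents that add atoms: tert-butyldimethylsilyl chloride, CC(C)(C)[Si](C)(C)Cl
Why: Routine imidazole-promoted silylation of a primary allylic alcohol gives an ether that withstands the amide base, the coupling and the sodium hydride of steps 3, 5 and 6, and zerovalent palladium cannot ionise it.

Step 3
Reactants: 3 (5E)-7-[(tert-butyldimethylsilyl)oxy]-6-methylhept-5-en-2-one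
Product: 5 (5E)-7-[(tert-butyldimethylsilyl)oxy]-6-methylhepta-1,5-dien-2-yl trifluoromethanesulfonate, via lithium enolate 4 (not isolated)
Conditions: LiN(iPr)2, THF, −78 °C; then PhNTf2, −78 to 0 °C
Reagents that add atoms: N-phenylbis(trifluoromethanesulfonimide), O=S(=O)(N(c1ccccc1)S(=O)(=O)C(F)(F)F)C(F)(F)F; LiN(iPr)2, [Li]N(C(C)C)C(C)C (lithium of 4 only)
Why: Kinetic deprotonation by a hindered lithium amide at −78 °C takes a methyl proton rather than a C11 methylene proton, and O-triflation of that enolate (standard enol triflate synthesis) fixes the 1,1-disubstituted alkene at C1.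

Step 4
Reactants: 6 2,2-dimethylbut-3-enoic acid
Product: 8 3,3-dimethylpent-4-en-2-one, via dilithium gem-diolate 7 (not isolated)
Conditions: MeLi (2.2 equiv), Et2O, 0 °C to rt; inverse quench into cold 1 M HCl
Reagents that add atoms: methyllithium, [Li]C
Why: In the classical conversion of a carboxylic acid into a methyl ketone the second MeLi adds to the lithium carboxylate and diolate 7 persists until the quench, so no ketone meets MeLi, and bringing in C6 here avoids a later enolate acylation by a sluggish neopentyl-type ester.

Step 5
Reactants: 5 (5E)-7-[(tert-butyldimethylsilyl)oxy]-6-methylhepta-1,5-dien-2-yl trifluoromethanesulfonate; 8 3,3-dimethylpent-4-en-2-one (2–3 equiv)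
Product: 9 (4E,9E)-11-[(tert-butyldimethylsilyl)oxy]-3,3,10-trimethyl-6-methylideneundeca-4,9-dien-2-one
Conditions: Pd(OAc)2 (5 mol %), PPh3 (10 mol %), LiCl, Et3N, DMF, 65 °C
Reagents that add atoms: none
Why: Mizoroki–Heck vinylation of an enol triflate, in which the alkenylpalladium unit bonds to the free CH2 end of 8 because the other alkene carbon is neopentylic, the only β-hydrogens available sit on C2 so that syn elimination gives the E C2=C3 alkene, and chloride keeps the neutral pathway that favours linear insertion.

Step 6
Reactants: 9 (4E,9E)-11-[(tert-butyldimethylsilyl)oxy]-3,3,10-trimethyl-6-methylideneundeca-4,9-dien-2-one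
Product: 11 methyl (5E,10E)-12-[(tert-butyldimethylsilyl)oxy]-4,4,11-trimethyl-7-methylidene-3-oxododeca-5,10-dienoate, via sodium enolate 10 (not isolated)
Conditions: NaH (2.5 equiv), (MeO)2CO, THF, reflux; AcOH quench, 0 °C
Reagents that add atoms: dimethyl carbonate, COC(=O)OC; sodium hydride, [Na+].[H-] (sodium of 10 only)
Why: Claisen-type C-methoxycarbonylation of a ketone enolate with dimethyl carbonate, well established for tert-alkyl methyl ketones, works here because quaternary C4 leaves the C6 methyl as the sole enolisable site and formation of the stabilised enolate 10 drives the equilibrium.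

Step 7
Reactants: 11 methyl (5E,10E)-12-[(tert-butyldimethylsilyl)oxy]-4,4,11-trimethyl-7-methylidene-3-oxododeca-5,10-dienoate
Product: 12 methyl (5E,10E)-12-hydroxy-4,4,11-trimethyl-7-methylidene-3-oxododeca-5,10-dienoate
Conditions: HF·pyridine, pyridine, THF, 0 °C to rt
Reagents that add atoms: none
Why: Fluoride-driven Si–O cleavage in a pyridine-buffered medium frees the primary allylic alcohol without harming the β-keto ester or the diene.

Step 8
Reactants: 12 methyl (5E,10E)-12-hydroxy-4,4,11-trimethyl-7-methylidene-3-oxododeca-5,10-dienoate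
Product: 13 methyl (5E,10E)-12-[(methoxycarbonyl)oxy]-4,4,11-trimethyl-7-methylidene-3-oxododeca-5,10-dienoate
Conditions: ClCO2Me, pyridine, CH2Cl2, 0 °C
Reagents that add atoms: methyl chloroformate, COC(=O)Cl
Why: O-Acylation of the primary alcohol by a chloroformate under pyridine is far faster than any reaction of the weakly enolised β-keto ester, and it installs a leaving group that later supplies its own base.

Step 9
Reactants: 13 methyl (5E,10E)-12-[(methoxycarbonyl)oxy]-4,4,11-trimethyl-7-methylidene-3-oxododeca-5,10-dienoate
Product: 14 methyl (4E,9E)-3,3,10-trimethyl-6-methylidene-2-oxocycloundeca-4,9-diene-1-carboxylate (racemic; the ester-bearing carbon C6 is its only stereocentre)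
Conditions: Pd(PPh3)4 (10 mol %), degassed THF, 65 °C, 13 added by syringe pump over about 15 h, final concentration about 1 mM
Reagents that add atoms: none
Why: Zerovalent palladium expels the carbonate of 13 to give a cationic η3-allyl complex over C7–C8–C9, CO2 departs, and the liberated methoxide removes a proton from C6, so the nucleophile arises only where and when the electrophile exists and no added base is needed. The soft enolate then bonds to the allyl unit on the face away from the metal, the normal course of the Tsuji–Trost reaction, whose ring-forming version with stabilised carbanions is established for medium and large carbocycles, eleven-membered ones included. The 11-membered ring closes in the endo sense, at the allyl terminus remote from the tether, which leaves C8=C9 inside the ring. C6 becomes a stereocentre without any control, which is accepted because step 10 turns it back into a CH2 group. The step needs C7 over C9 attack, retention of the E alkene, C- over O-alkylation and cyclisation over oligomerisation: C7 is the unhindered end of the allyl unit whereas bonding at substituted C9 would have to build a more strained nine-membered ring, the E substrate ionises to the syn complex and capture should outpace π–σ–π equilibration, O-allylation is reversible under the catalyst, and slow addition keeps free substrate scarce. The 1,3-diene bears no leaving group and stays a spectator, and the C4 gem-dimethyl group and the two E alkenes reduce the freedom of the chain.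

Step 10
Reactants: 14 methyl (4E,9E)-3,3,10-trimethyl-6-methylidene-2-oxocycloundeca-4,9-diene-1-carboxylate
Product: 15 (3E,8E)-2,2,9-trimethyl-5-methylidenecycloundeca-3,8-dien-1-one
Conditions: LiCl, H2O, DMSO, 125 °C
Reagents that add atoms: none
Why: Krapcho demethoxycarbonylation, in which chloride dealkylates the methyl ester by SN2 attack, the β-keto carboxylate loses CO2 and water protonates the enolate, erases the C6 stereocentre, and quaternary C4 prevents C2=C3 from moving into conjugation.

Step 11
Reactants: 15 (3E,8E)-2,2,9-trimethyl-5-methylidenecycloundeca-3,8-dien-1-one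
Product: 17 (1R,3E,8E)-2,2,9-trimethyl-5-methylidenecycloundeca-3,8-dien-1-ol, via catechol borate ester 16 (not isolated)
Conditions: (S)-2-methyl-CBS-oxazaborolidine (0.5 equiv), catecholborane, toluene, −78 to −40 °C; aqueous work-up
Reagents that add atoms: catecholborane, [H]B1Oc2ccccc2O1 (boron and catechol unit of 16 only; 17 keeps only its hydride)
Why: Corey–Bakshi–Shibata reduction, in which the ketone binds to the ring boron of the (S)-catalyst through the lone pair on the side of the small C6 methylene, away from bulky quaternary C4, and the catalyst-bound borane passes hydride through a six-membered transition state to the face that gives (R)-C5, the sense known for tert-alkyl methyl ketones, while catecholborane does not hydroborate alkenes at this temperature.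

Step 12
Reactants: 18 vanillic acid (4-hydroxy-3-methoxybenzoic acid)
Product: 19 tert-butyldimethylsilyl 4-[(tert-butyldimethylsilyl)oxy]-3-methoxybenzoate
Conditions: TBSCl (2.5 equiv), imidazole, DMF, rt
Reagents that add atoms: tert-butyldimethylsilyl chloride, CC(C)(C)[Si](C)(C)Cl
Why: Exhaustive silylation masks the phenol and also gives a silyl ester, the direct precursor of the acid chloride.

Step 13
Reactants: 19 tert-butyldimethylsilyl 4-[(tert-butyldimethylsilyl)oxy]-3-methoxybenzoate; 17 (1R,3E,8E)-2,2,9-trimethyl-5-methylidenecycloundeca-3,8-dien-1-ol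
Product: 21 (1R,3E,8E)-2,2,9-trimethyl-5-methylidenecycloundeca-3,8-dien-1-yl 4-[(tert-butyldimethylsilyl)oxy]-3-methoxybenzoate, via acid chloride 20 (not isolated)
Conditions: 19, (COCl)2, DMF (cat.), CH2Cl2, 0 °C to rt, evaporate; then 17, Et3N, DMAP, CH2Cl2, 0 to 40 °C
Reagents that add atoms: oxalyl chloride, O=C(Cl)C(=O)Cl (chlorine of 20 only, lost again in 21)
Why: Oxalyl chloride with catalytic DMF converts a silyl ester directly into the acid chloride without releasing HCl, and DMAP-catalysed acylation through the acylpyridinium ion esterifies the hindered alcohol at oxygen, so the C5–O bond and the (R) configuration are untouched.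

Step 14
Reactants: 21 (1R,3E,8E)-2,2,9-trimethyl-5-methylidenecycloundeca-3,8-dien-1-yl 4-[(tert-butyldimethylsilyl)oxy]-3-methoxybenzoate
Product: 22 (1R,3E,8E)-2,2,9-trimethyl-5-methylidenecycloundeca-3,8-dien-1-yl 4-hydroxy-3-methoxybenzoate (CNP0416843.1)
Conditions: n-Bu4NF, AcOH, THF, 0 °C
Reagents that add atoms: none
Why: Fluoride cleaves an aryl silyl ether rapidly, and the acetic acid buffer keeps the phenoxide from attacking the hindered benzoate, which is inert to these conditions.

Compound list
1 | 6-methylhept-5-en-2-one (sulcatone) | CC(C)=CCCC(C)=O | starting material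
2 | (5E)-7-hydroxy-6-methylhept-5-en-2-one | CC(=O)CC/C=C(C)/CO | intermediate
3 | (5E)-7-[(tert-butyldimethylsilyl)oxy]-6-methylhept-5-en-2-one | CC(=O)CC/C=C(C)/CO[Si](C)(C)C(C)(C)C | intermediate
4 | lithium (5E)-7-[(tert-butyldimethylsilyl)oxy]-6-methylhepta-1,5-dien-2-olate | [Li+].C=C([O-])CC/C=C(C)/CO[Si](C)(C)C(C)(C)C | intermediate
5 | (5E)-7-[(tert-butyldimethylsilyl)oxy]-6-methylhepta-1,5-dien-2-yl trifluoromethanesulfonate | C=C(OS(=O)(=O)C(F)(F)F)CC/C=C(C)/CO[Si](C)(C)C(C)(C)C | intermediate
6 | 2,2-dimethylbut-3-enoic acid | C=CC(C)(C)C(=O)O | starting material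
7 | dilithium 3,3-dimethylpent-4-ene-2,2-diolate | [Li+].[Li+].C=CC(C)(C)C(C)([O-])[O-] | intermediate
8 | 3,3-dimethylpent-4-en-2-one | C=CC(C)(C)C(C)=O | intermediate
9 | (4E,9E)-11-[(tert-butyldimethylsilyl)oxy]-3,3,10-trimethyl-6-methylideneundeca-4,9-dien-2-one | C=C(CC/C=C(C)/CO[Si](C)(C)C(C)(C)C)/C=C/C(C)(C)C(C)=O | intermediate
10 | sodium enolate (chelated, Z) of β-keto ester 11 | [Na+].C=C(CC/C=C(C)/CO[Si](C)(C)C(C)(C)C)/C=C/C(C)(C)/C([O-])=C/C(=O)OC | intermediate
11 | methyl (5E,10E)-12-[(tert-butyldimethylsilyl)oxy]-4,4,11-trimethyl-7-methylidene-3-oxododeca-5,10-dienoate | C=C(CC/C=C(C)/CO[Si](C)(C)C(C)(C)C)/C=C/C(C)(C)C(=O)CC(=O)OC | intermediate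
12 | methyl (5E,10E)-12-hydroxy-4,4,11-trimethyl-7-methylidene-3-oxododeca-5,10-dienoate | C=C(CC/C=C(C)/CO)/C=C/C(C)(C)C(=O)CC(=O)OC | intermediate
13 | methyl (5E,10E)-12-[(methoxycarbonyl)oxy]-4,4,11-trimethyl-7-methylidene-3-oxododeca-5,10-dienoate | C=C(CC/C=C(C)/COC(=O)OC)/C=C/C(C)(C)C(=O)CC(=O)OC | intermediate
14 | methyl (4E,9E)-3,3,10-trimethyl-6-methylidene-2-oxocycloundeca-4,9-diene-1-carboxylate, racemic | C=C1/C=C/C(C)(C)C(=O)C(C(=O)OC)C/C(C)=C/CC1 | intermediate
15 | (3E,8E)-2,2,9-trimethyl-5-methylidenecycloundeca-3,8-dien-1-one | C=C1/C=C/C(C)(C)C(=O)CC/C(C)=C/CC1 | intermediate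
16 | 2-{[(1R,3E,8E)-2,2,9-trimethyl-5-methylidenecycloundeca-3,8-dien-1-yl]oxy}-1,3,2-benzodioxaborole | C=C1/C=C/C(C)(C)[C@H](OB2Oc3ccccc3O2)CC/C(C)=C/CC1 | intermediate
17 | (1R,3E,8E)-2,2,9-trimethyl-5-methylidenecycloundeca-3,8-dien-1-ol | C=C1/C=C/C(C)(C)[C@H](O)CC/C(C)=C/CC1 | intermediate
18 | vanillic acid | COc1cc(C(=O)O)ccc1O | starting material
19 | tert-butyldimethylsilyl 4-[(tert-butyldimethylsilyl)oxy]-3-methoxybenzoate | COc1cc(C(=O)O[Si](C)(C)C(C)(C)C)ccc1O[Si](C)(C)C(C)(C)C | intermediate
20 | 4-[(tert-butyldimethylsilyl)oxy]-3-methoxybenzoyl chloride | COc1cc(C(=O)Cl)ccc1O[Si](C)(C)C(C)(C)C | intermediate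
21 | (1R,3E,8E)-2,2,9-trimethyl-5-methylidenecycloundeca-3,8-dien-1-yl 4-[(tert-butyldimethylsilyl)oxy]-3-methoxybenzoate | C=C1/C=C/C(C)(C)[C@H](OC(=O)c2ccc(O[Si](C)(C)C(C)(C)C)c(OC)c2)CC/C(C)=C/CC1 | intermediate
22 | (1R,3E,8E)-2,2,9-trimethyl-5-methylidenecycloundeca-3,8-dien-1-yl 4-hydroxy-3-methoxybenzoate | C=C1/C=C/C(C)(C)[C@H](OC(=O)c2ccc(O)c(OC)c2)CC/C(C)=C/CC1 | target

Total step count: 14. Longest linear sequence: 12 steps (steps 1–3, 5–11, 13 and 14, from sulcatone).

Steps most likely to fail

Step 9. Even at high dilution, intermolecular alkylation may outrun the costly closure of the eleven-membered ring. The η3-allyl complex may also lose a proton to form a conjugated diene instead of being captured, and the 1,3-diene may tie up the catalyst. The fallback closes the same bond without a metal. It sets out from alcohol 12, which an Appel reaction (CBr4, PPh3, CH2Cl2, 0 °C) should convert into the primary allylic bromide methyl (5E,10E)-12-bromo-4,4,11-trimethyl-7-methylidene-3-oxododeca-5,10-dienoate F1. Slow addition of this bromide to a suspension of Cs2CO3 in MeCN under high dilution should then join C6 to C7 by direct SN2 displacement by the caesium enolate. This is a known way of macrocyclising β-keto esters and malonates onto allylic halides, and the route is rejoined at 14.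

Step 5. Insertion may occur with the wrong regiochemistry, a palladium hydride may shift the 1,1-disubstituted double bond, or the diene product may be vinylated a second time. The fallback replaces C–H vinylation by a Stille coupling in which both alkene geometries are preformed. It sets out from triflate 5 and needs one further purchased building block, 2,2-dimethylbut-3-ynoic acid F2. MeLi (3.2 equiv, Et2O, then acid quench) should give 3,3-dimethylpent-4-yn-2-one F3. Hydrostannation with Bu3SnH and PdCl2(PPh3)2 (cat.) in THF should then place tin on the terminal carbon, away from the quaternary centre, and give (4E)-3,3-dimethyl-5-(tributylstannyl)pent-4-en-2-one F4. Coupling of this stannane with 5 (Pd(PPh3)4, LiCl, THF, 60 °C) returns to the route at 9.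

Step 11. Hydride transfer to the neopentyl-type ketone may be sluggish, and the conformational bias of the ring may work against the catalyst and erode facial selectivity. The fallback is resolution instead of asymmetric induction. It sets out from ketone 15, which LiAlH4 (Et2O, 0 °C) should reduce to racemic (3E,8E)-2,2,9-trimethyl-5-methylidenecycloundeca-3,8-dien-1-ol F5. Esterification with (S)-2-methoxy-2-phenylacetic acid (DCC, DMAP, CH2Cl2, 0 °C) should give two diastereomers to be separated by chromatography. These are (1R,3E,8E)-2,2,9-trimethyl-5-methylidenecycloundeca-3,8-dien-1-yl (2S)-2-methoxy-2-phenylacetate F6 and (1S,3E,8E)-2,2,9-trimethyl-5-methylidenecycloundeca-3,8-dien-1-yl (2S)-2-methoxy-2-phenylacetate F7. Saponification of the (1R) ester with LiOH in aqueous THF/MeOH rejoins the route at 17.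

Further compounds
F1 | step 9 | methyl (5E,10E)-12-bromo-4,4,11-trimethyl-7-methylidene-3-oxododeca-5,10-dienoate | C=C(CC/C=C(C)/CBr)/C=C/C(C)(C)C(=O)CC(=O)OC
F2 | step 5 | 2,2-dimethylbut-3-ynoic acid (bought) | C#CC(C)(C)C(=O)O
F3 | step 5 | 3,3-dimethylpent-4-yn-2-one | C#CC(C)(C)C(C)=O
F4 | step 5 | (4E)-3,3-dimethyl-5-(tributylstannyl)pent-4-en-2-one | CCCC[Sn](CCCC)(CCCC)/C=C/C(C)(C)C(C)=O
F5 | step 11 | racemic (3E,8E)-2,2,9-trimethyl-5-methylidenecycloundeca-3,8-dien-1-ol | C=C1/C=C/C(C)(C)C(O)CC/C(C)=C/CC1
F6 | step 11 | (1R,3E,8E)-2,2,9-trimethyl-5-methylidenecycloundeca-3,8-dien-1-yl (2S)-2-methoxy-2-phenylacetate | C=C1/C=C/C(C)(C)[C@H](OC(=O)[C@@H](OC)c2ccccc2)CC/C(C)=C/CC1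
F7 | step 11 | (1S,3E,8E)-2,2,9-trimethyl-5-methylidenecycloundeca-3,8-dien-1-yl (2S)-2-methoxy-2-phenylacetate | C=C1/C=C/C(C)(C)[C@@H](OC(=O)[C@@H](OC)c2ccccc2)CC/C(C)=C/CC1
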